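I started from amounts. In every flask here the substrate charge stands far above the enzyme charge, while the impurity charge is of the enzyme's own size, so I weighed impurity against enzyme.

in all of them: substrate 10 mM
- gamma: free enzyme 1 µM; impurity 0.63 µM; temperature 40 °C; the very flask that is asked about, followed so far
- eta: free enzyme 1 µM; impurity 1.3 µM; temperature 46 °C; run made earlier
- flask: free enzyme 1.0 µM; impurity 0.63 µM; temperature 40 °C; time 8.0 d

| run | time / h | product / % | substrate / % |
|---|---|---|---|
| gamma | 10.0 | 23 | 76 |
| gamma | 20.0 | 41 | 60 |
| gamma | 50.0 | 68 | 34 |
| gamma | 120 | 72 | 25 |
| eta | 4.00 | 6 | 95 |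
| eta | 8.00 | 4 | 95 |
| eta | 12.0 | 4 | 96 |
| eta | 20.0 | 1 | 93 |

(standard deviation of a reading: 1.5 percentage points)

- Friday's: at 8.0 d add free enzyme, 50.0 % of the amount charged, then wait 4.0 d
- Sunday's: at 8.0 d raise the temperature by 15 K, then wait 4.0 d
- Saturday's: change nothing and wait 4.0 d more
- Wednesday's: at 8.0 d take out 90 % of the product then present, then wait 4.0 d

- product taken out counts as made
- additions bring no volume worth counting

* product, in percent of the substrate first charged, at 8.0 d
* what to do for the largest gain in product; "none" if nothing gains more than 2 percentage points (Friday's / Sunday's / Saturday's / Wednesday's / none)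
* product present, with what was taken out counted in, in percent of the substrate first charged, after Sunday's
* product present, with what was taken out counted in, in percent of the substrate first charged, after Wednesday's

The bench rule for a poison is to subtract it from the catalyst charge, one for one. For the gamma flask, which is the flask asked about, one minus impurity over enzyme gave 0.370. I call this fraction of the enzyme charge that the impurity leaves the margin. While the margin is positive, the impurity is the limiting reagent of that poisoning.

The rule has a border where the ratio of impurity to enzyme passes one. Gamma's ratio was 0.630 and eta's 1.30. Eta's product read 6 % at 4.00 h and 1 % at 20.0 h, though eta was also hotter, so the readings alone could not separate the two settings.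

Gamma levelled near 72 % with 25 % of substrate beside it. That could be equilibrium or a used-up margin, so I expected about that product at the asked time. If the margin was used up, the plateau gave a yield of 1.95 substrate charges for each enzyme charge of margin. A fresh 50.0 % of enzyme at that yield would cover 97.5 %, well above the substrate remaining. But the gamma readings at 120 h put product at 2.88 times the substrate, so any enzyme loss tied to product would cut that yield. I therefore chose Friday's, with a gain below the substrate remaining.

The forecast parted from me on the choice: it gave 74 % now, 74 % after Sunday's, 90 % after Wednesday's and Wednesday's as best, holding that “Extra enzyme or waiting then gains nothing”.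

The flask gave 74.9 %. Friday's was best, bringing 16 percentage points, while Sunday's ended at 74.9 % and Wednesday's at 75.0 %.

    free enzyme + impurity → spent catalyst A (k = 4.00 × 10⁶ L mol⁻¹ h⁻¹, Ea = 45.0 kJ mol⁻¹)
    complex → free enzyme + product (k = 1100 h⁻¹, Ea = 88.0 kJ mol⁻¹)
    free enzyme + product → spent catalyst B (k = 7.40 L mol⁻¹ h⁻¹, Ea = 65.0 kJ mol⁻¹)
    free enzyme → unfolded enzyme (k = 0.00120 h⁻¹, Ea = 190 kJ mol⁻¹)
    substrate + free enzyme ⇌ complex (K = 120 L mol⁻¹, k = 3.50 × 10⁷ L mol⁻¹ h⁻¹, Ea = 29.0 kJ mol⁻¹, ΔH = −54.0 kJ mol⁻¹)
    (constants at 40 °C)

At 192 h the flask held 63.0 % of its enzyme as spent catalyst A, and spent catalyst B with unfolded enzyme held 37.0 %, beside 0.0259 % as free enzyme and 0.00775 % as complex, so the margin of 0.370 stood almost wholly in those two spent forms. Part of what held product at 74.9 % was the step from free enzyme + product to spent catalyst B: with it struck out, product reached 99.9 %. Friday's gain of 16 points shrank to 0.06 points without that step, and to 0 points without the falling back of complex to substrate + free enzyme. The neighbour with 0.0016 mM of impurity had a margin of −0.600, past the border, which leaves 37.5 % of its impurity charge over. That flask ended with 38 % of its impurity unspent and 3.17 % product.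

Readings and results are simulated on assumed constants; noise was put on by code.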